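## The problem

Kazinol B (22) is a (2S)-flavan. Ring A (7-hydroxy) is fused to the pyran ring C, and C2 carries a benzene ring B substituted at five of its six carbons: C1' by C2, C2' by a prenyl group, C3' by a free hydroxyl, and C4'/C5' by the oxygen and the vinyl carbon of a 2,2-dimethyl-2H-pyran (ring D). C2 is the only stereocentre, so nothing in the molecule can direct it; a reagent or catalyst must set it, and it must then be kept. Keeping it is not trivial: C2 is a benzylic ether carbon para to the C4' oxygen, so protonation of O1, a leaving group on C2 or a free 4'-phenoxide each open an ionisation or quinone methide path to the racemate. The two catechol oxygens of ring B must be told apart (O4' enters ring D, which closes on C5'; O3' stays free), and the prenyl group must reach C2', the most crowded carbon of the ring. The ortho-prenylphenol and the ring D double bond tolerate neither acid nor hydrogenation, so C3–C4 must be saturated early and the last protecting group must leave under base or fluoride. The feature that allows a short entry is ring C itself: C2 lies between O1 and C3, and C4 sits on C4a ortho to O1, so O1–C8a–C4a–C4 is the skeleton of a salicylaldehyde and C2/C3 are the β- and α-carbons of a ring B cinnamaldehyde.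

## Retrosynthesis

**22 from 21.** The O7–acyl bond is cut last. A pivalate is preferred to an acetal because it leaves by basic methanolysis, which touches neither the prenylphenol, the chromene nor the C2 ether.

**21 from 19, and 19 from 16 and 18.** The C2'–CH2 bond is cut by a retro-aromatic Claisen step to the tertiary allyl ether 19, and the O3'–C bond then leads to phenol 16 and carbonate 18 (one step from alcohol 17). Direct C-prenylation under acid would favour the open C6' or ring A. In 19 the sigmatropic shift can only end at C2', because the other ortho carbon of O3' (C4') carries the ring D oxygen. The forward reaction must etherify at the tertiary allyl terminus and rearrange into a flanked position.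

**16 from 15, 15 from 13, 13 from 11 and 12.** Ring D is opened at O4'–CMe2 and C5'–CH by a retro propargyl Claisen/electrocyclisation sequence, leaving phenol 11 and chloride 12. The silyloxy group on C3' blocks one ortho position of O4', so closure can only occur at C5'. Compound 11 has no alkene. The forward etherification must not shift the silyl group from O3' to O4' and must not open ring C through the 4'-phenoxide.

**11 from 10, 10 from 9.** The C3–CHO bond is restored (retro-decarbonylation), then the C3=C4 double bond and the O4' benzyl ether (retro-hydrogenation). Saturation comes before decarbonylation deliberately: the 2-aryl-2H-chromene 9 can open thermally by a retro-oxa-6π process to an achiral ortho-quinone methide, so heating it with rhodium would risk the stereocentre, whereas chroman 10 has no such path. The formyl carbon is the price of the ring-forming step; its removal is one neutral step.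

**9 from 2 and 7.** O1–C2 and C3–C4 are cut together. Against closing O1–C2 by displacement at a C2 carbinol (a leaving group on a para-oxygenated benzylic carbon), this cut forms the C–O bond by conjugate addition and closes ring C by a C–C bond, with C2 set by an amine catalyst. The precursors are two achiral aldehydes.

**7 from 5 and 6, 5 from 4, 4 from 3; 2 from 1.** The enal double bond is cut to aldehyde 5 and ylide 6; the two ring B oxygens are differentiated on 3 through the higher acidity of the 4-hydroxyl. Benzyl on O4' leaves in the same hydrogenation that saturates C3–C4. Triisopropylsilyl on O3' survives that step and is the silyl group least prone to migrate. Pivalate on O7 (from 1) also makes the formyl group of 2 a better aldol acceptor.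

## Roads not taken

**Alternative 1:** The cut goes through ring B at C1'–C2 and C2'–CH2. Fluoride releases the C1'–C2' aryne from silyl triflate A2; the copper acetylide of propargyl arene A3 adds at C1', and the aryl copper at C2' is trapped by an allyl halide, giving A1 without closing a ring.
- Merits: the carbon substituent at crowded C2' is installed in the same operation that joins the two halves, with regiochemistry set by the C3' oxygen of the aryne. In this respect it is better than the chosen plan, which reaches C2' only by a late Claisen step.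
- Weak points: A1 has no stereocentre. C2 is an alkyne carbon that must be hydrated with the right regiochemistry, reduced asymmetrically and closed onto the ring A bromide by a metal-catalysed C–O coupling. The allyl group must still become prenyl. The acetonide frees both catechol oxygens at once, so the O3'/O4' choice for ring D is unsolved. The doubly activated CH2 of A3 can isomerise to an allene under base.
- Comparison: the chosen plan sets against the better C2' control one catalytic step that delivers ring C and the stereocentre, and oxygens differentiated from the first step.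

**Alternative 2:** The cut removes the prenyl C2'–CH2 bond and the ring D bonds C5'–CH and O4'–CMe2 in one heating of diether A5. The allyl ether rearranges to C2', the propargyl ether to C5', then hydrogen shift and oxa-6π closure give A4.
- Merits: both C5 units and ring D arrive in one late operation, each ether having one free ortho carbon. It is about two steps shorter than steps 8–13 of the chosen plan, so in step economy it is better.
- Weak points: A5 needs two bulky tertiary ethers on neighbouring oxygens, which still requires the same O3'/O4' differentiation and a difficult second etherification. The new prenylphenol sits through the hotter propargyl rearrangement. The final acetal cleavage of A4 puts acid on the prenylphenol, the chromene and the C2 ether. The alternative does not address C2.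
- Comparison: the chosen plan uses the same two pericyclic reactions, run separately, each at its own temperature with the other oxygen masked, and ends in base. The cascade could be grafted onto the chosen ring C construction if A5 proved accessible.

**Alternative 3:** The cut is O1–C8a. A hindered lithium amide converts carbinol A7 into its alkoxide and, by deprotonation at C8 and chloride loss, into the C8a–C8 aryne; the alkoxide adds at C8a (6-exo-dig) to give A6.
- Merits: the stereocentre is made by asymmetric ketone reduction and its C–O bond is never broken. Ring D is already present, and neither decarbonylation nor hydrogenation follows. In predictability of enantiocontrol it is at least as good as the chosen plan.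
- Weak points: A7 needs a longer linear synthesis, including a chemoselective saturation beside an aryl chloride and a chromene. Excess strong base can add to the aryne or deprotonate benzylic positions. Six-membered alkoxide–aryne closures are less common than five-membered ones. The acetal on O7 again ends the route in acid.
- Comparison: the chosen plan sets against it a catalytic, base-free union of two aldehydes made in one and three steps, and an acid-free end game.

Key step: step 5

Remark on the chemistry: flavan numbering (O1, C2–C4, C4a–C8a; ring B C1'–C6') is used for all intermediates.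

Assumption: the sense of induction in step 5 is assigned from the usual steric model for diarylprolinol silyl ether iminium ions (attack anti to the diaryl(silyloxy)methyl arm of the (E)-s-trans iminium), on which the (S)-catalyst gives the required configuration; the (R)-catalyst is equally available should the model fail here.

## Route

Step 1
Reactants: 1 2,4-dihydroxybenzaldehyde
Product: 2 4-formyl-3-hydroxyphenyl pivalate
Conditions: PivCl (1.05 equiv), Et3N, CH2Cl2, 0 °C
Reagents that add atoms: pivaloyl chloride, CC(C)(C)C(=O)Cl
Why: Regioselective O-acylation; the 2-hydroxyl is hydrogen-bonded to the formyl group and is the poorer nucleophile, so one equivalent of acid chloride should esterify O4 only. The pivalate survives every later step, leaves under K2CO3/MeOH, and makes the formyl group a better aldol acceptor in step 5.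

Step 2
Reactants: 3 3,4-dihydroxybenzaldehyde
Product: 4 4-(benzyloxy)-3-hydroxybenzaldehyde
Conditions: BnBr (1.1 equiv), NaHCO3, NaI (cat.), DMF, 40 °C
Reagents that add atoms: benzyl bromide, BrCc1ccccc1
Why: Williamson etherification with a base that ionises only the 4-hydroxyl, which is para to the formyl group and the more acidic; a known regioselective monobenzylation.

Step 3
Reactants: 4 4-(benzyloxy)-3-hydroxybenzaldehyde
Product: 5 4-(benzyloxy)-3-(triisopropylsilyloxy)benzaldehyde
Conditions: TIPSCl, imidazole, DMF, rt
Reagents that add atoms: chlorotriisopropylsilane, CC(C)[Si](Cl)(C(C)C)C(C)C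
Why: Standard phenol silylation; triisopropylsilyl survives hydrogenation and heat and is the silyl group least prone to 1,4 O-to-O migration in catechols.

Step 4
Reactants: 5 4-(benzyloxy)-3-(triisopropylsilyloxy)benzaldehyde; 6 (triphenylphosphoranylidene)acetaldehyde
Product: 7 (E)-3-[4-(benzyloxy)-3-(triisopropylsilyloxy)phenyl]prop-2-enal
Conditions: PhMe, 80 °C
Reagents that add atoms: none
Why: Wittig olefination with a formyl-stabilised ylide, an (E)-selective two-carbon homologation of aromatic aldehydes; the ylide is kept near one equivalent to limit a second homologation.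

Step 5
Reactants: 2 4-formyl-3-hydroxyphenyl pivalate; 7 (E)-3-[4-(benzyloxy)-3-(triisopropylsilyloxy)phenyl]prop-2-enal
Product: 9 (2R)-2-[4-(benzyloxy)-3-(triisopropylsilyloxy)phenyl]-3-formyl-2H-chromen-7-yl pivalate, via oxa-Michael enamine 8 (not isolated)
Conditions: (S)-α,α-diphenylprolinol trimethylsilyl ether (20 mol%), 2-nitrobenzoic acid (20 mol%), 4 Å MS, PhMe, 0 °C to rt, dark
Reagents that add atoms: none
Why: This is the known amine-catalysed domino oxa-Michael/aldol condensation of salicylaldehydes with cinnamaldehydes (iminium, then enamine catalysis). The catalyst and 7 form an (E)-s-trans iminium ion; the phenol oxygen of 2 adds to its β-carbon (C2) on the Si face, the one turned away from the diphenyl(trimethylsilyloxy)methyl arm, which sets the only stereocentre. Enamine 8 then attacks the neighbouring formyl carbon (C4) in a 6-(enolexo)-exo-trig aldol that closes ring C through the C3–C4 bond; dehydration and hydrolysis release 9 and the amine. The oxa-Michael step is reversible, so the selectivity rests on fast, irreversible aldol–dehydration, which the pivaloyloxy-substituted formyl group of 2 should favour. Chemoselectivity lies in the substrate: O2 of 2 is its only free hydroxyl and the only oxygen that can close a six-membered ring. The donor-substituted enal 7 should give a less electrophilic iminium ion than cinnamaldehyde, which the acid cocatalyst and high concentration are meant to offset. The medium places no leaving group on C2; 9 is (R) only because the formyl-bearing C3 outranks C1', the spatial arrangement being that of the (2S)-target.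

Step 6
Reactants: 9 (2R)-2-[4-(benzyloxy)-3-(triisopropylsilyloxy)phenyl]-3-formyl-2H-chromen-7-yl pivalate
Product: 10 (2S)-3-formyl-2-[4-hydroxy-3-(triisopropylsilyloxy)phenyl]-3,4-dihydro-2H-chromen-7-yl pivalate (both C3 epimers)
Conditions: H2 (1 atm), 10% Pd/C, EtOAc, rt
Reagents that add atoms: none
Why: Heterogeneous hydrogenation of the conjugated C3=C4 bond with hydrogenolysis of the O4' benzyl ether; C2 is untouched and the C3 epimers converge in step 7. Saturation precedes any heating because the 2H-pyran of 9 could open by retro-oxa-6π electrocyclisation; in neutral EtOAc the cyclic C2–O1 bond is expected to survive, as it does when flavan benzyl ethers are debenzylated.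

Step 7
Reactants: 10 (2S)-3-formyl-2-[4-hydroxy-3-(triisopropylsilyloxy)phenyl]-3,4-dihydro-2H-chromen-7-yl pivalate
Product: 11 (2S)-2-[4-hydroxy-3-(triisopropylsilyloxy)phenyl]-3,4-dihydro-2H-chromen-7-yl pivalate
Conditions: RhCl(PPh3)3 (1.1 equiv), PhMe, 100 °C
Reagents that add atoms: none
Why: Tsuji–Wilkinson decarbonylation; the formyl C–H adds to monovalent rhodium, CO migrates to the metal and C3–H reductive elimination follows without base, so the β-aryloxy aldehyde is not enolised and C2 stays fixed. The stoichiometric complex keeps the temperature below that of catalytic variants.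

Step 8
Reactants: 11 (2S)-2-[4-hydroxy-3-(triisopropylsilyloxy)phenyl]-3,4-dihydro-2H-chromen-7-yl pivalate; 12 3-chloro-3-methylbut-1-yne
Product: 13 (2S)-2-[4-(2-methylbut-3-yn-2-yloxy)-3-(triisopropylsilyloxy)phenyl]-3,4-dihydro-2H-chromen-7-yl pivalate
Conditions: DBU (1.3 equiv), CuCl2 (1 mol%), MeCN, −5 to 0 °C
Reagents that add atoms: none
Why: Copper-catalysed O-alkylation of a phenol with a tertiary propargylic chloride, the standard route to aryl 1,1-dimethylpropargyl ethers. Low temperature and short contact with base are meant to outrun silyl migration from O3' to O4' and opening of ring C from the 4'-phenoxide.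

Step 9
Reactants: 13 (2S)-2-[4-(2-methylbut-3-yn-2-yloxy)-3-(triisopropylsilyloxy)phenyl]-3,4-dihydro-2H-chromen-7-yl pivalate
Product: 15 (2S)-2-[2,2-dimethyl-8-(triisopropylsilyloxy)-2H-chromen-6-yl]-3,4-dihydro-2H-chromen-7-yl pivalate, via ortho-allenylphenol 14 (not isolated)
Conditions: o-xylene, 140 °C
Reagents that add atoms: none
Why: Aryl propargyl ether Claisen rearrangement to C5', the only free ortho carbon of O4', gives allenylphenol 14 after enolisation; a 1,5-hydrogen shift to the ortho-quinone methide and oxa-6π electrocyclisation close ring D. The neutral thermal conditions leave the saturated ring C and C2 alone.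

Step 10
Reactants: 15 (2S)-2-[2,2-dimethyl-8-(triisopropylsilyloxy)-2H-chromen-6-yl]-3,4-dihydro-2H-chromen-7-yl pivalate
Product: 16 (2S)-2-(8-hydroxy-2,2-dimethyl-2H-chromen-6-yl)-3,4-dihydro-2H-chromen-7-yl pivalate
Conditions: TBAF, AcOH (1.1 equiv each), THF, 0 °C
Reagents that add atoms: none
Why: Fluoride cleavage of an aryl silyl ether; the acetic acid buffer keeps the medium from becoming basic enough to attack the aryl pivalate.

Step 11
Reactants: 17 2-methylbut-3-en-2-ol
Product: 18 tert-butyl 2-methylbut-3-en-2-yl carbonate
Conditions: n-BuLi, THF, −78 to 0 °C; then Boc2O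
Reagents that add atoms: di-tert-butyl dicarbonate, CC(C)(C)OC(=O)OC(=O)OC(C)(C)C
Why: Acylation of the lithium alkoxide of a tertiary allylic alcohol, the usual preparation of this allylating reagent.

Step 12
Reactants: 16 (2S)-2-(8-hydroxy-2,2-dimethyl-2H-chromen-6-yl)-3,4-dihydro-2H-chromen-7-yl pivalate; 18 tert-butyl 2-methylbut-3-en-2-yl carbonate
Product: 19 (2S)-2-[2,2-dimethyl-8-(2-methylbut-3-en-2-yloxy)-2H-chromen-6-yl]-3,4-dihydro-2H-chromen-7-yl pivalate
Conditions: Pd(PPh3)4 (5 mol%), THF, 0 °C to rt
Reagents that add atoms: none
Why: Tsuji–Trost O-allylation; zerovalent palladium ionises the carbonate with loss of CO2, the tert-butoxide formed deprotonates the phenol, and the phenoxide attacks the more substituted allyl terminus under kinetic control, a known route to aryl 1,1-dimethylallyl ethers. No external base is present, and the ring D double bond and the aryl pivalate are inert to the catalyst.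

Step 13
Reactants: 19 (2S)-2-[2,2-dimethyl-8-(2-methylbut-3-en-2-yloxy)-2H-chromen-6-yl]-3,4-dihydro-2H-chromen-7-yl pivalate
Product: 21 (2S)-2-[8-hydroxy-2,2-dimethyl-7-(3-methylbut-2-en-1-yl)-2H-chromen-6-yl]-3,4-dihydro-2H-chromen-7-yl pivalate, via ortho-dienone 20 (not isolated)
Conditions: PhMe, 110 °C
Reagents that add atoms: none
Why: Aromatic Claisen rearrangement; the allyl terminus bonds to C2', the only ortho carbon of O3' that bears hydrogen, with allylic inversion, so the tertiary ether becomes the linear 3-methylbut-2-enyl group and dienone 20 enolises to the phenol. Tertiary allyl aryl ethers rearrange at this moderate temperature.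

Step 14
Reactants: 21 (2S)-2-[8-hydroxy-2,2-dimethyl-7-(3-methylbut-2-en-1-yl)-2H-chromen-6-yl]-3,4-dihydro-2H-chromen-7-yl pivalate
Product: 22 kazinol B
Conditions: K2CO3, MeOH, rt, argon
Reagents that add atoms: none
Why: Base-mediated transesterification of the aryl pivalate; no acid meets the ortho-prenylphenol, the chromene or the C2 benzylic ether, and carbonate offers no path to epimerise C2.

## Compound list

1 | 2,4-dihydroxybenzaldehyde | O=Cc1ccc(O)cc1O | starting material
2 | 4-formyl-3-hydroxyphenyl pivalate | CC(C)(C)C(=O)Oc1ccc(C=O)c(O)c1 | intermediate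
3 | 3,4-dihydroxybenzaldehyde | O=Cc1ccc(O)c(O)c1 | starting material
4 | 4-(benzyloxy)-3-hydroxybenzaldehyde | O=Cc1ccc(OCc2ccccc2)c(O)c1 | intermediate
5 | 4-(benzyloxy)-3-(triisopropylsilyloxy)benzaldehyde | O=Cc1ccc(OCc2ccccc2)c(O[Si](C(C)C)(C(C)C)C(C)C)c1 | intermediate
6 | (triphenylphosphoranylidene)acetaldehyde | O=CC=P(c1ccccc1)(c1ccccc1)c1ccccc1 | starting material
7 | (E)-3-[4-(benzyloxy)-3-(triisopropylsilyloxy)phenyl]prop-2-enal | O=C/C=C/c1ccc(OCc2ccccc2)c(O[Si](C(C)C)(C(C)C)C(C)C)c1 | intermediate
8 | 3-({(1S,2E)-1-[4-(benzyloxy)-3-(triisopropylsilyloxy)phenyl]-3-[(2S)-2-[diphenyl(trimethylsilyloxy)methyl]pyrrolidin-1-yl]prop-2-en-1-yl}oxy)-4-formylphenyl pivalate (catalyst-bound oxa-Michael enamine) | CC(C)[Si](C(C)C)(C(C)C)Oc1cc([C@@H](Oc2cc(OC(=O)C(C)(C)C)ccc2C=O)/C=C/N2CCC[C@H]2C(O[Si](C)(C)C)(c2ccccc2)c2ccccc2)ccc1OCc1ccccc1 | intermediate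
9 | (2R)-2-[4-(benzyloxy)-3-(triisopropylsilyloxy)phenyl]-3-formyl-2H-chromen-7-yl pivalate | CC(C)[Si](C(C)C)(C(C)C)Oc1cc([C@@H]2C(C=O)=Cc3ccc(OC(=O)C(C)(C)C)cc3O2)ccc1OCc1ccccc1 | intermediate
10 | (2S)-3-formyl-2-[4-hydroxy-3-(triisopropylsilyloxy)phenyl]-3,4-dihydro-2H-chromen-7-yl pivalate (both C3 epimers) | CC(C)[Si](C(C)C)(C(C)C)Oc1cc([C@@H]2C(C=O)Cc3ccc(OC(=O)C(C)(C)C)cc3O2)ccc1O | intermediate
11 | (2S)-2-[4-hydroxy-3-(triisopropylsilyloxy)phenyl]-3,4-dihydro-2H-chromen-7-yl pivalate | CC(C)[Si](C(C)C)(C(C)C)Oc1cc([C@@H]2CCc3ccc(OC(=O)C(C)(C)C)cc3O2)ccc1O | intermediate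
12 | 3-chloro-3-methylbut-1-yne | C#CC(C)(C)Cl | starting material
13 | (2S)-2-[4-(2-methylbut-3-yn-2-yloxy)-3-(triisopropylsilyloxy)phenyl]-3,4-dihydro-2H-chromen-7-yl pivalate | C#CC(C)(C)Oc1ccc([C@@H]2CCc3ccc(OC(=O)C(C)(C)C)cc3O2)cc1O[Si](C(C)C)(C(C)C)C(C)C | intermediate
14 | (2S)-2-[4-hydroxy-3-(3-methylbuta-1,2-dien-1-yl)-5-(triisopropylsilyloxy)phenyl]-3,4-dihydro-2H-chromen-7-yl pivalate | CC(C)=C=Cc1cc([C@@H]2CCc3ccc(OC(=O)C(C)(C)C)cc3O2)cc(O[Si](C(C)C)(C(C)C)C(C)C)c1O | intermediate
15 | (2S)-2-[2,2-dimethyl-8-(triisopropylsilyloxy)-2H-chromen-6-yl]-3,4-dihydro-2H-chromen-7-yl pivalate | CC(C)[Si](C(C)C)(C(C)C)Oc1cc([C@@H]2CCc3ccc(OC(=O)C(C)(C)C)cc3O2)cc2C=CC(C)(C)Oc12 | intermediate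
16 | (2S)-2-(8-hydroxy-2,2-dimethyl-2H-chromen-6-yl)-3,4-dihydro-2H-chromen-7-yl pivalate | Oc1cc([C@@H]2CCc3ccc(OC(=O)C(C)(C)C)cc3O2)cc2C=CC(C)(C)Oc12 | intermediate
17 | 2-methylbut-3-en-2-ol | C=CC(C)(C)O | starting material
18 | tert-butyl 2-methylbut-3-en-2-yl carbonate | C=CC(C)(C)OC(=O)OC(C)(C)C | intermediate
19 | (2S)-2-[2,2-dimethyl-8-(2-methylbut-3-en-2-yloxy)-2H-chromen-6-yl]-3,4-dihydro-2H-chromen-7-yl pivalate | C=CC(C)(C)Oc1cc([C@@H]2CCc3ccc(OC(=O)C(C)(C)C)cc3O2)cc2C=CC(C)(C)Oc12 | intermediate
20 | (2S)-2-[2,2-dimethyl-7-(3-methylbut-2-en-1-yl)-8-oxo-7,8-dihydro-2H-chromen-6-yl]-3,4-dihydro-2H-chromen-7-yl pivalate (either configuration at the prenyl-bearing carbon) | CC(C)=CCC1C(=O)C2=C(C=CC(C)(C)O2)C=C1[C@@H]1CCc3ccc(OC(=O)C(C)(C)C)cc3O1 | intermediate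
21 | (2S)-2-[8-hydroxy-2,2-dimethyl-7-(3-methylbut-2-en-1-yl)-2H-chromen-6-yl]-3,4-dihydro-2H-chromen-7-yl pivalate | CC(C)=CCc1c([C@@H]2CCc3ccc(OC(=O)C(C)(C)C)cc3O2)cc2c(c1O)OC(C)(C)C=C2 | intermediate
22 | kazinol B, (2S)-2-[8-hydroxy-2,2-dimethyl-7-(3-methylbut-2-en-1-yl)-2H-chromen-6-yl]-3,4-dihydro-2H-chromen-7-ol | CC(C)=CCc1c([C@@H]2CCc3ccc(O)cc3O2)cc2c(c1O)OC(C)(C)C=C2 | target

## Step count and risks

Total: 14 steps. Longest linear sequence: 12 steps (from 3 through steps 2–10 and 12–14). Ring A enters after one step (step 1) and the prenyl donor after one step (step 11).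

**Step 5 (key step).** The most likely failures are erosion of enantioselectivity, if the oxa-Michael adduct reverts faster than the aldol step traps it, and low conversion, because the donor-substituted enal gives a weakly electrophilic iminium ion and the amine can be sequestered by the salicylaldehyde. The fallback makes the O1–C2 bond by iridium-catalysed asymmetric allylic etherification and closes ring C by olefin metathesis. It sets out from 7 and 2 and returns at 11. Luche reduction of 7 (NaBH4, CeCl3) should give the cinnamyl alcohol F1, and methyl chloroformate with pyridine its methyl carbonate F2. [Ir(cod)Cl]2 with a binaphthol-derived phosphoramidite ligand and the phenoxide of 2 should then give the branched (S)-allyl aryl ether F3. Wittig methylenation of its formyl group (Ph3P=CH2) should give the vinylarene F4, and the second-generation Grubbs catalyst should close ring C to the flav-3-ene F5 with loss of ethene. Hydrogenation over Pd/C saturates C3–C4 and removes benzyl, which rejoins the route at 11 with no decarbonylation.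

**Step 7.** CO extrusion from the hindered secondary acyl complex may be slow. At the temperature then needed, loss of the β-aryloxy group from the alkyl–rhodium intermediate or opening of the para-hydroxybenzylic ether would destroy ring C. The fallback removes the extra carbon as CO2 by a radical chain at room temperature instead of as CO on a metal. It sets out from 9 and returns at 11. Pinnick oxidation of the enal (NaClO2, NaH2PO4, 2-methylbut-2-ene, t-BuOH/H2O), run on 9 because it has no free phenol, should give the 2H-chromene-3-carboxylic acid F6. Hydrogenation over Pd/C then saturates C3–C4 and removes benzyl to give the chroman-3-carboxylic acid F7 as a mixture of C3 epimers. DCC and N-hydroxypyridine-2-thione, used without an acyl-transfer catalyst so that the hindered 4'-phenol is not esterified, should convert it in the dark into the Barton ester F8. Irradiation with visible light in the presence of 2-methylpropane-2-thiol then brings about reductive decarboxylation to 11. The secondary C3 radical is reduced by the thiol faster than it can expel the O1 aryloxyl radical, and C2 is not involved.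

**Step 8.** Under base the silyl group may migrate from O3' to O4', which would scramble the two catechol oxygens, and the 4'-phenoxide may open ring C through a para-quinone methide. The fallback sets out from 11 and returns at 15 without a free phenoxide. The titanium phenoxide formed from 11 and Ti(OEt)4 is condensed with 3-methylbut-2-enal in hot toluene (ortho-hydroxyalkylation at C5', dehydration, oxa-6π closure), which builds ring D directly.

**Step 13.** Rearrangement into the flanked C2' may be slow. It could then lose to ipso attack at C4' followed by a Cope shift to C6', or to ionisation of the tertiary ether back to the phenol. The fallback sets out from 16 and returns at 21. The sodium phenoxide of 16 is C-alkylated with prenyl bromide in toluene; in a non-polar medium this favours the ortho carbon, and C2' is the only free one.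

## Further compounds

F1 | step 5 | (E)-3-[4-(benzyloxy)-3-(triisopropylsilyloxy)phenyl]prop-2-en-1-ol | OC/C=C/c1ccc(OCc2ccccc2)c(O[Si](C(C)C)(C(C)C)C(C)C)c1
F2 | step 5 | (E)-3-[4-(benzyloxy)-3-(triisopropylsilyloxy)phenyl]prop-2-en-1-yl methyl carbonate | COC(=O)OC/C=C/c1ccc(OCc2ccccc2)c(O[Si](C(C)C)(C(C)C)C(C)C)c1
F3 | step 5 | 3-({(1S)-1-[4-(benzyloxy)-3-(triisopropylsilyloxy)phenyl]prop-2-en-1-yl}oxy)-4-formylphenyl pivalate | CC(C)[Si](C(C)C)(C(C)C)Oc1cc([C@@H](Oc2cc(OC(=O)C(C)(C)C)ccc2C=O)C=C)ccc1OCc1ccccc1
F4 | step 5 | 3-({(1S)-1-[4-(benzyloxy)-3-(triisopropylsilyloxy)phenyl]prop-2-en-1-yl}oxy)-4-vinylphenyl pivalate | CC(C)[Si](C(C)C)(C(C)C)Oc1cc([C@@H](Oc2cc(OC(=O)C(C)(C)C)ccc2C=C)C=C)ccc1OCc1ccccc1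
F5 | step 5 | (2S)-2-[4-(benzyloxy)-3-(triisopropylsilyloxy)phenyl]-2H-chromen-7-yl pivalate | CC(C)[Si](C(C)C)(C(C)C)Oc1cc([C@@H]2C=Cc3ccc(OC(=O)C(C)(C)C)cc3O2)ccc1OCc1ccccc1
F6 | step 7 | (2R)-2-[4-(benzyloxy)-3-(triisopropylsilyloxy)phenyl]-7-(pivaloyloxy)-2H-chromene-3-carboxylic acid | CC(C)[Si](C(C)C)(C(C)C)Oc1cc([C@@H]2C(C(=O)O)=Cc3ccc(OC(=O)C(C)(C)C)cc3O2)ccc1OCc1ccccc1
F7 | step 7 | (2S)-2-[4-hydroxy-3-(triisopropylsilyloxy)phenyl]-7-(pivaloyloxy)-3,4-dihydro-2H-chromene-3-carboxylic acid (both C3 epimers) | CC(C)[Si](C(C)C)(C(C)C)Oc1cc([C@@H]2C(C(=O)O)Cc3ccc(OC(=O)C(C)(C)C)cc3O2)ccc1O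
F8 | step 7 | 2-thioxopyridin-1(2H)-yl (2S)-2-[4-hydroxy-3-(triisopropylsilyloxy)phenyl]-7-(pivaloyloxy)-3,4-dihydro-2H-chromene-3-carboxylate (Barton ester, both C3 epimers) | CC(C)[Si](C(C)C)(C(C)C)Oc1cc([C@@H]2C(C(=O)ON4C=CC=CC4=S)Cc3ccc(OC(=O)C(C)(C)C)cc3O2)ccc1O
F0 | step 8 | none | none
F0 | step 13 | none | none
A1 | alternative 1 | 3-bromo-4-[3-(4-allyl-2,2-dimethyl-1,3-benzodioxol-5-yl)prop-2-yn-1-yl]phenyl pivalate | C=CCc1c(C#CCc2ccc(OC(=O)C(C)(C)C)cc2Br)ccc2OC(C)(C)Oc12
A2 | alternative 1 | 2,2-dimethyl-4-(trimethylsilyl)-1,3-benzodioxol-5-yl trifluoromethanesulfonate | CC1(C)Oc2ccc(OS(=O)(=O)C(F)(F)F)c([Si](C)(C)C)c2O1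
A3 | alternative 1 | 3-bromo-4-(prop-2-yn-1-yl)phenyl pivalate | C#CCc1ccc(OC(=O)C(C)(C)C)cc1Br
A4 | alternative 2 | 7-O-(methoxymethyl)kazinol B | CC(C)=CCc1c([C@@H]2CCc3ccc(OCOC)cc3O2)cc2c(c1O)OC(C)(C)C=C2
A5 | alternative 2 | (2S)-7-(methoxymethoxy)-2-[3-(2-methylbut-3-en-2-yloxy)-4-(2-methylbut-3-yn-2-yloxy)phenyl]-3,4-dihydro-2H-chromene | C=CC(C)(C)Oc1cc([C@@H]2CCc3ccc(OCOC)cc3O2)ccc1OC(C)(C)C#C
A6 | alternative 3 | (2S)-2-[2,2-dimethyl-8-(triisopropylsilyloxy)-2H-chromen-6-yl]-7-(methoxymethoxy)-3,4-dihydro-2H-chromene | CC(C)[Si](C(C)C)(C(C)C)Oc1cc([C@@H]2CCc3ccc(OCOC)cc3O2)cc2C=CC(C)(C)Oc12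
A7 | alternative 3 | (1S)-3-[2-chloro-4-(methoxymethoxy)phenyl]-1-[2,2-dimethyl-8-(triisopropylsilyloxy)-2H-chromen-6-yl]propan-1-ol | CC(C)[Si](C(C)C)(C(C)C)Oc1cc([C@@H](O)CCc2ccc(OCOC)cc2Cl)cc2C=CC(C)(C)Oc12
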